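## Retrosynthetic overview

1. The target is epiguibourtinidol-(4β→8)-epicatechin. The last C–C disconnection is the interflavan bond C4(upper)–C8(lower): benzyl-protected (−)-epicatechin adds to an upper flavan-4-yl cation anti to O3, and global hydrogenolysis follows.
2. The upper flavan is opened at O1–C8a. Ring C is closed onto ring A by this aryl–oxygen bond, so the C2–O bond is never broken and the 2,3-cis pair is simply a threo 1,2-diol monoether.
3. Enabling feature: ring A is a phenol whose C7–OH is para to C4a. Oxidation to the p-quinol (C4a carbinol) turns the unfunctionalized C8a, meta to that OH, into an enone β-carbon six atoms from O1; oxa-Michael addition and loss of water then rebuild ring A with O1 attached.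
4. The acyclic precursor comes from D-tyrosine (ring A, C4 and the C3 stereocentre) and 4-(benzyloxy)phenylmagnesium bromide (ring B; C2 set by chelation-controlled addition).
5. Ring order: rings A and B and the whole lower flavan are bought in; ring C of the upper unit is the only ring formed (step 8), before C4 activation and 4→8 coupling.

Key step: step 8

Remark on the chemistry: 12 and 15 are each drawn as one stereoisomer at centres that the next event erases (ring fusion of 12, C4 of 15); their epimers converge on the same product. Reagent 7 is taken as purchasable.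

## Route

Step 1
Reactants: 1 D-tyrosine
Product: 2 (R)-2-hydroxy-3-(4-hydroxyphenyl)propanoic acid
Conditions: NaNO2, 1 M H2SO4, H2O, 0 °C to rt
Reagents that add atoms: water O
Why: Diazotization-hydrolysis of an α-amino acid proceeds with net retention (the carboxylate displaces N2 to an α-lactone that water reopens, a double inversion), so the (R) centre of 1 becomes the future C3 of the upper unit.

Step 2
Reactants: 2 (R)-2-hydroxy-3-(4-hydroxyphenyl)propanoic acid
Product: 3 methyl (R)-2-hydroxy-3-(4-hydroxyphenyl)propanoate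
Conditions: MeOH, H2SO4 (cat.), reflux
Reagents that add atoms: methanol CO
Why: Fischer esterification converts only the carboxylic acid and leaves the stereocentre and both hydroxyl groups untouched.

Step 3
Reactants: 3 methyl (R)-2-hydroxy-3-(4-hydroxyphenyl)propanoate
Product: 4 methyl (R)-3-[4-[(tert-butyldimethylsilyl)oxy]phenyl]-2-hydroxypropanoate
Conditions: TBSCl (1.05 equiv), imidazole, CH2Cl2, 0 °C
Reagents that add atoms: tert-butyldimethylsilyl chloride CC(C)(C)[Si](C)(C)Cl
Why: Silylation with one equivalent of silyl chloride should take the more acidic, unhindered phenol before the hydrogen-bonded α-hydroxy ester hydroxyl, giving a ring A protecting group orthogonal to benzyl.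

Step 4
Reactants: 4 methyl (R)-3-[4-[(tert-butyldimethylsilyl)oxy]phenyl]-2-hydroxypropanoate
Product: 5 methyl (R)-2-(benzyloxy)-3-[4-[(tert-butyldimethylsilyl)oxy]phenyl]propanoate
Conditions: BnBr, Ag2O, Et2O, rt, dark
Reagents that add atoms: benzyl bromide BrCc1ccccc1
Why: Silver oxide-mediated Williamson benzylation works without a strong base, so the α-alkoxy ester is not enolized and the configuration is kept.

Step 5
Reactants: 5 methyl (R)-2-(benzyloxy)-3-[4-[(tert-butyldimethylsilyl)oxy]phenyl]propanoate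
Product: 6 (R)-2-(benzyloxy)-3-[4-[(tert-butyldimethylsilyl)oxy]phenyl]propanal
Conditions: i-Bu2AlH (1.1 equiv), CH2Cl2, −78 °C; Rochelle salt work-up
Reagents that add atoms: none
Why: Partial reduction with i-Bu2AlH stops at the chelated aluminium hemiacetal of an α-alkoxy ester at −78 °C, which releases the aldehyde only on work-up.

Step 6
Reactants: 6 (R)-2-(benzyloxy)-3-[4-[(tert-butyldimethylsilyl)oxy]phenyl]propanal; 7 4-(benzyloxy)phenylmagnesium bromide
Product: 8 (1R,2R)-2-(benzyloxy)-1-[4-(benzyloxy)phenyl]-3-[4-[(tert-butyldimethylsilyl)oxy]phenyl]propan-1-ol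
Conditions: MgBr2·OEt2, CH2Cl2, −78 °C; then 7 (THF solution), −78 °C
Reagents that add atoms: none
Why: Chelation-controlled Grignard addition (Cram chelate model): magnesium bridges the carbonyl and the α-benzyloxy oxygen and the aryl group enters from the side of the α-hydrogen, which should give the threo (1R,2R) carbinol, the future C2 of the flavan.

Step 7
Reactants: 8 (1R,2R)-2-(benzyloxy)-1-[4-(benzyloxy)phenyl]-3-[4-[(tert-butyldimethylsilyl)oxy]phenyl]propan-1-ol
Product: 9 (1R,2R)-2-(benzyloxy)-1-[4-(benzyloxy)phenyl]-3-(4-hydroxyphenyl)propan-1-ol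
Conditions: Bu4NF, AcOH, THF, 0 °C
Reagents that add atoms: none
Why: Fluoride desilylation cleaves the aryl silyl ether selectively and leaves both benzyl ethers and the benzylic alcohol intact, so ring A becomes the only free phenol.

Step 8
Reactants: 9 (1R,2R)-2-(benzyloxy)-1-[4-(benzyloxy)phenyl]-3-(4-hydroxyphenyl)propan-1-ol
Product: 13 (2R,3R)-3-(benzyloxy)-2-[4-(benzyloxy)phenyl]chroman-7-ol, via p-peroxyquinol 10 (not isolated), via p-quinol 11 (not isolated), via bicyclic enone 12 (not isolated)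
Conditions: Oxone (2KHSO5·KHSO4·K2SO4), NaHCO3, MeCN/H2O, rt; Me2S; K2CO3 (cat.), rt; extraction, then TsOH·H2O (cat.), toluene, 50 °C
Reagents that add atoms: none
Why: Singlet oxygen released from Oxone in bicarbonate adds to the phenolate of ring A at C4a (para to the C7 oxygen) to give p-peroxyquinol 10, which Me2S reduces to p-quinol 11; the C2 hydroxyl then adds to the enone β-carbon C8a in a base-catalysed oxa-Michael reaction that forms the ring-closing O1–C8a bond (cis-fused 12), and acid-catalysed loss of the C4a hydroxyl together with the C8a hydrogen, through the dienol (an arene hydrate), restores ring A as the 7-hydroxychroman 13. Each event is a known reaction type on p-alkylphenols and p-quinols (Oxone-mediated dearomatization, intramolecular oxa-Michael addition to 4-hydroxycyclohexadienones, dehydrative rearomatization of such adducts to meta-substituted phenols), run here in sequence without isolation. Only ring C is closed, in the 6-exo-trig mode. No stereocentre of 13 is created: C2 and C3 come unchanged from 9 because the C2–O bond is never broken, and the ring-fusion centres C4a and C8a of 12 are erased on aromatization, so both diastereotopic enone termini converge on one product. Chemoselectivity rests on ring A being the only free phenol (ring B and the benzyl groups are ethers, inert to singlet oxygen), and regioselectivity on O3 being benzylated, so that only O1 can add and the five-membered alternative is excluded. The Michael addition is completed under base before any acid is added, so that the acid-labile 4-(benzyloxy)benzylic alcohol of 11 is already tied up as the ring ether when dehydration starts.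

Step 9
Reactants: 13 (2R,3R)-3-(benzyloxy)-2-[4-(benzyloxy)phenyl]chroman-7-ol
Product: 14 (2R,3R)-3,7-bis(benzyloxy)-2-[4-(benzyloxy)phenyl]chromane
Conditions: BnBr, K2CO3, DMF, rt
Reagents that add atoms: benzyl bromide BrCc1ccccc1
Why: Williamson etherification of the phenol caps ring A so that it cannot compete as a nucleophile in the later cation chemistry; with ring B benzylated there is no base-induced opening at C2.

Step 10
Reactants: 14 (2R,3R)-3,7-bis(benzyloxy)-2-[4-(benzyloxy)phenyl]chromane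
Product: 15 (2R,3R,4S)-3,7-bis(benzyloxy)-2-[4-(benzyloxy)phenyl]-4-(2-ethoxyethoxy)chromane
Conditions: DDQ (1.5 equiv), 2-ethoxyethanol, CH2Cl2, rt
Reagents that add atoms: 2-ethoxyethanol CCOCCO
Why: DDQ benzylic oxidation (oxidative C–H alkoxylation) should abstract hydride from C4, which is para to the 7-benzyloxy group and ortho to O1 on the most electron-rich ring, and the alcohol traps the cation anti to the 3-benzyloxy group; the new C4 centre is ionized again in step 12 and is therefore inconsequential.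

Step 11
Reactants: 16 (−)-epicatechin
Product: 17 (2R,3R)-5,7-bis(benzyloxy)-2-[3,4-bis(benzyloxy)phenyl]chroman-3-ol
Conditions: BnBr (4.2 equiv), K2CO3, DMF, 0 °C to rt
Reagents that add atoms: benzyl bromide BrCc1ccccc1
Why: Williamson etherification with carbonate benzylates the four phenols only, because the aliphatic 3-hydroxyl is not deprotonated, and it leaves C8 of the phloroglucinol-type ring free as the nucleophilic site.

Step 12
Reactants: 15 (2R,3R,4S)-3,7-bis(benzyloxy)-2-[4-(benzyloxy)phenyl]-4-(2-ethoxyethoxy)chromane; 17 (2R,3R)-5,7-bis(benzyloxy)-2-[3,4-bis(benzyloxy)phenyl]chroman-3-ol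
Product: 18 (2R,3R)-5,7-bis(benzyloxy)-8-[(2R,3R,4R)-3,7-bis(benzyloxy)-2-[4-(benzyloxy)phenyl]chroman-4-yl]-2-[3,4-bis(benzyloxy)phenyl]chroman-3-ol
Conditions: 17 (4 equiv), TMSOTf (0.2 equiv), CH2Cl2, −78 to −30 °C
Reagents that add atoms: none
Why: Lewis acid-mediated Friedel–Crafts alkylation: TMSOTf ionizes the C4 ether to the flavan-4-yl cation stabilized by O1 and the 7-benzyloxy group, and C8 of 17 attacks the half-chair cation anti to the 3-benzyloxy group, which should set C4 as R (3,4-trans, 4β), while excess 17 suppresses oligomerization.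

Step 13
Reactants: 18 (2R,3R)-5,7-bis(benzyloxy)-8-[(2R,3R,4R)-3,7-bis(benzyloxy)-2-[4-(benzyloxy)phenyl]chroman-4-yl]-2-[3,4-bis(benzyloxy)phenyl]chroman-3-ol
Product: 19 (2R,3R,4R)-4-[(2R,3R)-2-(3,4-dihydroxyphenyl)-3,5,7-trihydroxychroman-8-yl]-2-(4-hydroxyphenyl)chromane-3,7-diol (CNP0118995.2)
Conditions: H2 (1 atm), Pd(OH)2/C, THF/MeOH/H2O, rt
Reagents that add atoms: none
Why: Catalytic hydrogenolysis removes all seven benzyl ethers under neutral conditions, which spare the acid-labile interflavan bond and the ring C–O bonds and touch no stereocentre.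

## Compound list

1 | D-tyrosine | N[C@H](Cc1ccc(O)cc1)C(=O)O | starting material
2 | (R)-2-hydroxy-3-(4-hydroxyphenyl)propanoic acid | O[C@H](Cc1ccc(O)cc1)C(=O)O | intermediate
3 | methyl (R)-2-hydroxy-3-(4-hydroxyphenyl)propanoate | O[C@H](Cc1ccc(O)cc1)C(=O)OC | intermediate
4 | methyl (R)-3-[4-[(tert-butyldimethylsilyl)oxy]phenyl]-2-hydroxypropanoate | O[C@H](Cc1ccc(O[Si](C)(C)C(C)(C)C)cc1)C(=O)OC | intermediate
5 | methyl (R)-2-(benzyloxy)-3-[4-[(tert-butyldimethylsilyl)oxy]phenyl]propanoate | C(c1ccccc1)O[C@H](Cc1ccc(O[Si](C)(C)C(C)(C)C)cc1)C(=O)OC | intermediate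
6 | (R)-2-(benzyloxy)-3-[4-[(tert-butyldimethylsilyl)oxy]phenyl]propanal | C(c1ccccc1)O[C@H](Cc1ccc(O[Si](C)(C)C(C)(C)C)cc1)C=O | intermediate
7 | 4-(benzyloxy)phenylmagnesium bromide | Br[Mg]c1ccc(OCc2ccccc2)cc1 | starting material
8 | (1R,2R)-2-(benzyloxy)-1-[4-(benzyloxy)phenyl]-3-[4-[(tert-butyldimethylsilyl)oxy]phenyl]propan-1-ol | O[C@H](c1ccc(OCc2ccccc2)cc1)[C@H](OCc1ccccc1)Cc1ccc(O[Si](C)(C)C(C)(C)C)cc1 | intermediate
9 | (1R,2R)-2-(benzyloxy)-1-[4-(benzyloxy)phenyl]-3-(4-hydroxyphenyl)propan-1-ol | O[C@H](c1ccc(OCc2ccccc2)cc1)[C@H](OCc1ccccc1)Cc1ccc(O)cc1 | intermediate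
10 | 4-[(2R,3R)-2-(benzyloxy)-3-[4-(benzyloxy)phenyl]-3-hydroxypropyl]-4-hydroperoxycyclohexa-2,5-dien-1-one (p-peroxyquinol) | O[C@H](c1ccc(OCc2ccccc2)cc1)[C@H](OCc1ccccc1)CC1(OO)C=CC(=O)C=C1 | intermediate
11 | 4-[(2R,3R)-2-(benzyloxy)-3-[4-(benzyloxy)phenyl]-3-hydroxypropyl]-4-hydroxycyclohexa-2,5-dien-1-one (p-quinol) | O[C@H](c1ccc(OCc2ccccc2)cc1)[C@H](OCc1ccccc1)CC1(O)C=CC(=O)C=C1 | intermediate
12 | (2R,3R,4aS,8aS)-3-(benzyloxy)-2-[4-(benzyloxy)phenyl]-4a-hydroxy-2,3,4,4a,8,8a-hexahydro-7H-chromen-7-one (cis-fused bicyclic enone; the 4aR,8aR cis-fused isomer converges) | O=C1C=C[C@@]2(O)C[C@@H](OCc3ccccc3)[C@@H](c3ccc(OCc4ccccc4)cc3)O[C@H]2C1 | intermediate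
13 | (2R,3R)-3-(benzyloxy)-2-[4-(benzyloxy)phenyl]chroman-7-ol | Oc1ccc2c(c1)O[C@H](c1ccc(OCc3ccccc3)cc1)[C@H](OCc1ccccc1)C2 | intermediate
14 | (2R,3R)-3,7-bis(benzyloxy)-2-[4-(benzyloxy)phenyl]chromane | C(Oc1ccc2c(c1)O[C@H](c1ccc(OCc3ccccc3)cc1)[C@H](OCc1ccccc1)C2)c1ccccc1 | intermediate
15 | (2R,3R,4S)-3,7-bis(benzyloxy)-2-[4-(benzyloxy)phenyl]-4-(2-ethoxyethoxy)chromane | CCOCCO[C@@H]1[C@@H](OCc2ccccc2)[C@@H](c2ccc(OCc3ccccc3)cc2)Oc2cc(OCc3ccccc3)ccc21 | intermediate
16 | (−)-epicatechin, (2R,3R)-2-(3,4-dihydroxyphenyl)chromane-3,5,7-triol | O[C@@H]1Cc2c(O)cc(O)cc2O[C@@H]1c1ccc(O)c(O)c1 | starting material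
17 | (2R,3R)-5,7-bis(benzyloxy)-2-[3,4-bis(benzyloxy)phenyl]chroman-3-ol | O[C@@H]1Cc2c(OCc3ccccc3)cc(OCc3ccccc3)cc2O[C@@H]1c1ccc(OCc2ccccc2)c(OCc2ccccc2)c1 | intermediate
18 | (2R,3R)-5,7-bis(benzyloxy)-8-[(2R,3R,4R)-3,7-bis(benzyloxy)-2-[4-(benzyloxy)phenyl]chroman-4-yl]-2-[3,4-bis(benzyloxy)phenyl]chroman-3-ol | c1ccccc1COc1ccc([C@H]2Oc3cc(OCc4ccccc4)ccc3[C@H](c3c(OCc4ccccc4)cc(OCc4ccccc4)c4c3O[C@H](c3ccc(OCc5ccccc5)c(OCc5ccccc5)c3)[C@H](O)C4)[C@H]2OCc2ccccc2)cc1 | intermediate
19 | (2R,3R,4R)-4-[(2R,3R)-2-(3,4-dihydroxyphenyl)-3,5,7-trihydroxychroman-8-yl]-2-(4-hydroxyphenyl)chromane-3,7-diol | Oc1ccc([C@H]2Oc3cc(O)ccc3[C@H](c3c(O)cc(O)c4c3O[C@H](c3ccc(O)c(O)c3)[C@H](O)C4)[C@H]2O)cc1 | target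

## Step count and risks

Total step count: 13 steps. Longest linear sequence: 12 steps (steps 1 to 10, 12 and 13); step 11 is a one-step branch.

Steps most likely to fail:

1. Step 8. The dehydrative rearomatization may stall at the bicyclic enone, or the acid it needs may ionize the benzylic C2–O bond (scrambling C2) or reverse the Michael addition. The fallback makes the same O1–C8a bond by cross-coupling onto a ring A that already carries a leaving group at C8a; it sets out from Grignard reagent 7 and returns to the route at 14. Commercial 2-bromo-4-hydroxybenzaldehyde is benzylated (BnBr, K2CO3, DMF) to 4-(benzyloxy)-2-bromobenzaldehyde F1, reduced (NaBH4, MeOH) to [4-(benzyloxy)-2-bromophenyl]methanol F2 and converted (PBr3, CH2Cl2, 0 °C) into 4-(benzyloxy)-2-bromo-1-(bromomethyl)benzene F3. Evans alkylation of commercial (S)-4-benzyl-3-[(benzyloxy)acetyl]oxazolidin-2-one with F3 (NaN(SiMe3)2, THF, −78 °C) should give (S)-4-benzyl-3-[(R)-2-(benzyloxy)-3-[4-(benzyloxy)-2-bromophenyl]propanoyl]oxazolidin-2-one F4, by attack anti to the benzyl group of the auxiliary. LiBH4 (THF/H2O, 0 °C) then releases (R)-2-(benzyloxy)-3-[4-(benzyloxy)-2-bromophenyl]propan-1-ol F5, and Dess–Martin periodinane gives (R)-2-(benzyloxy)-3-[4-(benzyloxy)-2-bromophenyl]propanal F6. Chelation-controlled addition of 7 as in step 6 gives (1R,2R)-2-(benzyloxy)-1-[4-(benzyloxy)phenyl]-3-[4-(benzyloxy)-2-bromophenyl]propan-1-ol F7. Intramolecular Buchwald–Hartwig etherification of the aryl bromide with the benzylic alcohol (Pd(OAc)2, 2-(di-tert-butylphosphino)-1,1'-binaphthyl, Cs2CO3, toluene, 80 °C) closes ring C to 14, so steps 7 to 9 are bypassed.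

2. Step 10. Hydride abstraction may take place at C2 (benzylic to ring B and next to O1) instead of C4, or run on to the 4-ketone. The fallback moves the oxidation ahead of the benzylation and uses the free phenol of ring A; it sets out from 13 and returns at 15. Oxidation of 13 with DDQ (1.0 equiv) in CH2Cl2/2-ethoxyethanol at −20 °C takes the p-alkylphenol to its p-quinone methide (C7 carbonyl, C4 methide), which can form only at C4. 1,6-Addition of the alcohol anti to the 3-benzyloxy group should give (2R,3R,4S)-3-(benzyloxy)-2-[4-(benzyloxy)phenyl]-4-(2-ethoxyethoxy)chroman-7-ol F8, and benzylation (BnBr, K2CO3, DMF) then gives 15.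

3. Step 6. Chelation control may erode because THF competes for magnesium, or the α-benzyloxy aldehyde may enolize and lose configuration. The fallback replaces substrate control by catalyst control; it sets out from ester 5 and returns at 8. Treatment of 5 with MeNH(OMe)·HCl and i-PrMgCl (THF, −20 °C) gives (R)-2-(benzyloxy)-3-[4-[(tert-butyldimethylsilyl)oxy]phenyl]-N-methoxy-N-methylpropanamide F9, and addition of 7 gives (R)-2-(benzyloxy)-1-[4-(benzyloxy)phenyl]-3-[4-[(tert-butyldimethylsilyl)oxy]phenyl]propan-1-one F10. Noyori asymmetric transfer hydrogenation (RuCl(p-cymene)[(S,S)-TsDPEN], HCO2H/Et3N, rt) should deliver hydride to the aryl ketone under catalyst control and give the (1R) carbinol 8.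

## Further compounds

F1 | step 8 | 4-(benzyloxy)-2-bromobenzaldehyde | O=Cc1ccc(OCc2ccccc2)cc1Br
F2 | step 8 | [4-(benzyloxy)-2-bromophenyl]methanol | OCc1ccc(OCc2ccccc2)cc1Br
F3 | step 8 | 4-(benzyloxy)-2-bromo-1-(bromomethyl)benzene | BrCc1ccc(OCc2ccccc2)cc1Br
F4 | step 8 | (S)-4-benzyl-3-[(R)-2-(benzyloxy)-3-[4-(benzyloxy)-2-bromophenyl]propanoyl]oxazolidin-2-one | O=C1OC[C@H](Cc2ccccc2)N1C(=O)[C@H](OCc1ccccc1)Cc1ccc(OCc2ccccc2)cc1Br
F5 | step 8 | (R)-2-(benzyloxy)-3-[4-(benzyloxy)-2-bromophenyl]propan-1-ol | OC[C@H](OCc1ccccc1)Cc1ccc(OCc2ccccc2)cc1Br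
F6 | step 8 | (R)-2-(benzyloxy)-3-[4-(benzyloxy)-2-bromophenyl]propanal | O=C[C@H](OCc1ccccc1)Cc1ccc(OCc2ccccc2)cc1Br
F7 | step 8 | (1R,2R)-2-(benzyloxy)-1-[4-(benzyloxy)phenyl]-3-[4-(benzyloxy)-2-bromophenyl]propan-1-ol | O[C@H](c1ccc(OCc2ccccc2)cc1)[C@H](OCc1ccccc1)Cc1ccc(OCc2ccccc2)cc1Br
F8 | step 10 | (2R,3R,4S)-3-(benzyloxy)-2-[4-(benzyloxy)phenyl]-4-(2-ethoxyethoxy)chroman-7-ol | CCOCCO[C@@H]1[C@@H](OCc2ccccc2)[C@@H](c2ccc(OCc3ccccc3)cc2)Oc2cc(O)ccc21
F9 | step 6 | (R)-2-(benzyloxy)-3-[4-[(tert-butyldimethylsilyl)oxy]phenyl]-N-methoxy-N-methylpropanamide | CON(C)C(=O)[C@H](OCc1ccccc1)Cc1ccc(O[Si](C)(C)C(C)(C)C)cc1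
F10 | step 6 | (R)-2-(benzyloxy)-1-[4-(benzyloxy)phenyl]-3-[4-[(tert-butyldimethylsilyl)oxy]phenyl]propan-1-one | O=C(c1ccc(OCc2ccccc2)cc1)[C@H](OCc1ccccc1)Cc1ccc(O[Si](C)(C)C(C)(C)C)cc1
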